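**Plan**

Rings are lettered A (2,4,6-trihydroxyphenyl end) to F (3,4,5-trihydroxyphenyl end); ring C is numbered C1 (O–ring B), C2 (H), C3, C4, C5 (OH), C6 (O–ring D).
Retrosynthesis: the fifteen O–CH3 bonds are cut first, then ring C at C2–C3 and C1–C6 (cycloaddition bonds) and C3–C4 (electrocyclic bond), giving an A–B aryl ethynyl ether and a D–E–F-substituted cyclobutenone.
Enabling feature: ring C has five oxygens and one C–H, with the two aryloxy groups vicinal on C1 and C6. H–C2≡C1–O is therefore an ynol ether, and C3–C6 with their four oxygens are an oxygenated vinylketene, which a squaric acid derivative supplies.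
Further cuts: the cyclobutenone at its O–ring D bond (squaric acid dichloride), and the ethers D–O–E, E–O–F and A–O–B by copper couplings that pair a hindered phenol with an unhindered or formyl-activated partner.
Forward: rings A, B, D, E and F are bought as arenes; E is joined to D and then to F (steps 1–5), the four-membered ring is attached (6–9), A–B is made and turned into the ynol ether (10–14), ring C is formed last (15), and all methyl ethers are cleaved (16).
Stereochemistry: the target has no stereocentre; the single centre made on the way (C4 of the cyclobutenone, racemic) is erased when ring C aromatises.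

Key step: step 15

Assumption: 4-bromo-2,6-dimethoxyphenol, 2,4,6-trimethoxyphenol, 5-bromo-1,2,3-trimethoxybenzene and (3,4,5-trimethoxyphenyl)boronic acid are taken as catalogue compounds, and the air-sensitive polyphenol is isolated under argon.

Abbreviations used in names: AB-aryloxy = 2,6-dimethoxy-4-(2,4,6-trimethoxyphenoxy)phenoxy; DEF-aryloxy = 3,5-dimethoxy-4-[3,4,5-trimethoxy-2-(3,4,5-trimethoxyphenoxy)phenoxy]phenoxy.

**Route**

Step 1
Reactants: 1 5-bromo-1,2,3-trimethoxybenzene
Product: 2 6-bromo-2,3,4-trimethoxybenzaldehyde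
Conditions: Cl2CHOMe, TiCl4, CH2Cl2, 0 °C; then ice-water
Reagents that add atoms: dichloromethyl methyl ether, COC(Cl)Cl; water, O
Why: Rieche formylation should give a single aldehyde, because the two open positions of 1 are equivalent and each lies ortho and para to methoxy groups, so the formyl group must end up beside bromine.

Step 2
Reactants: 2 6-bromo-2,3,4-trimethoxybenzaldehyde; 3 4-bromo-2,6-dimethoxyphenol
Product: 4 6-(4-bromo-2,6-dimethoxyphenoxy)-2,3,4-trimethoxybenzaldehyde
Conditions: CuI (10 mol %), picolinic acid (20 mol %), K3PO4, DMSO, 90 °C, Ar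
Reagents that add atoms: none
Why: In this Ullmann diaryl ether coupling the bromide of 2 is activated by its ortho-formyl group whereas the bromide of phenoxide 3 sits para to the oxido group and is deactivated, and the picolinic acid ligand suits 2,6-disubstituted phenols, so cross-coupling should outrun self-condensation of 3.

Step 3
Reactants: 4 6-(4-bromo-2,6-dimethoxyphenoxy)-2,3,4-trimethoxybenzaldehyde
Product: 6 6-(4-bromo-2,6-dimethoxyphenoxy)-2,3,4-trimethoxyphenol, via aryl formate 5 (not isolated)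
Conditions: mCPBA, CH2Cl2, 0 °C → rt; then K2CO3 (cat.), MeOH, rt
Reagents that add atoms: mCPBA, OOC(=O)c1cccc(Cl)c1
Why: Baeyer–Villiger oxidation of an electron-rich benzaldehyde proceeds with aryl migration (Dakin-type) to the formate, which mild methanolysis cleaves without touching the aryl bromide or the ethers.

Step 4
Reactants: 6 6-(4-bromo-2,6-dimethoxyphenoxy)-2,3,4-trimethoxyphenol; 7 (3,4,5-trimethoxyphenyl)boronic acid
Product: 8 5-bromo-1,3-dimethoxy-2-[3,4,5-trimethoxy-2-(3,4,5-trimethoxyphenoxy)phenoxy]benzene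
Conditions: Cu(OAc)2 (1 equiv), pyridine, 4 Å MS, CH2Cl2, dry air, rt
Reagents that add atoms: none
Why: The Chan–Lam coupling joins a di-ortho-substituted phenol to an unhindered, electron-rich arylboronic acid at room temperature and leaves the ring D bromide untouched, which a hot Ullmann coupling would not guarantee.

Step 5
Reactants: 8 5-bromo-1,3-dimethoxy-2-[3,4,5-trimethoxy-2-(3,4,5-trimethoxyphenoxy)phenoxy]benzene
Product: 9 3,5-dimethoxy-4-[3,4,5-trimethoxy-2-(3,4,5-trimethoxyphenoxy)phenoxy]phenol (DEF phenol)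
Conditions: Pd2(dba)3 (2 mol %), tBuXPhos (8 mol %), KOH, 1,4-dioxane/H2O (1:1), 100 °C; then 1 M HCl
Reagents that add atoms: potassium hydroxide, [K+].[OH-]
Why: Palladium-catalysed hydroxylation of aryl bromides with KOH and a bulky biarylphosphine (a Buchwald–Hartwig-type C–O coupling) is reliable for electron-rich bromides, and 8 carries only ether groups besides the bromide.

Step 6
Reactants: 10 squaric acid
Product: 11 squaric acid dichloride (3,4-dichlorocyclobut-3-ene-1,2-dione)
Conditions: (COCl)2 (2.2 equiv), DMF (cat.), CH2Cl2, rt → 40 °C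
Reagents that add atoms: oxalyl chloride, O=C(Cl)C(=O)Cl
Why: Chlorination of the vinylogous acid with oxalyl chloride and catalytic DMF (Vilsmeier-type activation) is the standard preparation of this dichloride.

Step 7
Reactants: 11 squaric acid dichloride; 9 DEF phenol
Product: 13 3-methoxy-4-(DEF-aryloxy)cyclobut-3-ene-1,2-dione, via chloro methoxy squarate 12 (not isolated)
Conditions: MeOH (1.0 equiv), iPr2NEt (1.0 equiv), CH2Cl2, −78 → −20 °C; then 9, iPr2NEt (1.1 equiv), −78 → 0 °C
Reagents that add atoms: methanol, CO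
Why: Two successive addition–elimination reactions at a vinylogous acid chloride are used, the first chloride reacting with one equivalent of methanol at low temperature and the less reactive ester chloride 12 then acylating phenoxide 9, so that the aryl squarate is never exposed to free methanol.

Step 8
Reactants: 13 3-methoxy-4-(DEF-aryloxy)cyclobut-3-ene-1,2-dione
Product: 14 racemic 4-hydroxy-3-methoxy-2-(DEF-aryloxy)cyclobut-2-en-1-one
Conditions: LiAlH(OtBu)3 (1.05 equiv), THF, −78 °C; pH 7 buffer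
Reagents that add atoms: none
Why: 1,2-Reduction of squarates by LiAlH(OtBu)3 is established, and in 13 hydride should choose the carbonyl beside the methoxy-bearing carbon because that carbonyl is conjugated with the weaker aryloxy donor and is the less shielded one, giving the carbinol as a racemate whose centre is erased in step 15.

Step 9
Reactants: 14 racemic 4-hydroxy-3-methoxy-2-(DEF-aryloxy)cyclobut-2-en-1-one
Product: 15 racemic 3,4-dimethoxy-2-(DEF-aryloxy)cyclobut-2-en-1-one
Conditions: MeI, Ag2O, 4 Å MS, MeCN, rt, dark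
Reagents that add atoms: iodomethane, CI
Why: Purdie methylation with Ag2O and MeI is neutral enough for a 4-hydroxycyclobutenone, and the methyl cap is needed because a free hydroxyl would let the later vinylketene close to a butenolide.

Step 10
Reactants: 3 4-bromo-2,6-dimethoxyphenol
Product: 16 2-(benzyloxy)-5-bromo-1,3-dimethoxybenzene
Conditions: BnBr, K2CO3, DMF, rt
Reagents that add atoms: benzyl bromide, BrCc1ccccc1
Why: Williamson etherification masks the phenol that later becomes the ynol ether oxygen with a group that survives hot base and copper and leaves by hydrogenolysis.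

Step 11
Reactants: 16 2-(benzyloxy)-5-bromo-1,3-dimethoxybenzene; 17 2,4,6-trimethoxyphenol
Product: 18 2-(benzyloxy)-1,3-dimethoxy-5-(2,4,6-trimethoxyphenoxy)benzene
Conditions: CuI (10 mol %), picolinic acid (20 mol %), K3PO4, DMSO, 100 °C, Ar
Reagents that add atoms: none
Why: Ullmann coupling under CuI/picolinic acid conditions pairs the hindered, electron-rich phenol 17 with a bromide that has two free ortho positions, the favourable polarity for such ethers.

Step 12
Reactants: 18 2-(benzyloxy)-1,3-dimethoxy-5-(2,4,6-trimethoxyphenoxy)benzene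
Product: 19 2,6-dimethoxy-4-(2,4,6-trimethoxyphenoxy)phenol (AB phenol)
Conditions: H2 (1 atm), 10% Pd/C, EtOAc/MeOH, rt
Reagents that add atoms: none
Why: Catalytic hydrogenolysis cleaves the benzyl ether only, diaryl and methyl ethers being inert.

Step 13
Reactants: 19 AB phenol; 20 trichloroethylene
Product: 22 2-{[(E)-1,2-dichloroethenyl]oxy}-1,3-dimethoxy-5-(2,4,6-trimethoxyphenoxy)benzene, via dichloroacetylene 21 (not isolated)
Conditions: K2CO3, DMF, 70 °C, Ar
Reagents that add atoms: none
Why: Base converts trichloroethylene into dichloroacetylene, to which the phenoxide adds in anti fashion (nucleophilic vinylic substitution by elimination–addition) to give the (E)-dichlorovinyl ether, and the small linear electrophile should tolerate the two flanking methoxy groups.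

Step 14
Reactants: 22 2-{[(E)-1,2-dichloroethenyl]oxy}-1,3-dimethoxy-5-(2,4,6-trimethoxyphenoxy)benzene
Product: 25 2-(ethynyloxy)-1,3-dimethoxy-5-(2,4,6-trimethoxyphenoxy)benzene (AB ynol ether), via chloroethynyl ether 23 (not isolated), via lithium acetylide 24 (not isolated)
Conditions: n-BuLi (2.2 equiv), THF, −78 → −40 °C; MeOH, −78 °C; cold neutral work-up, used at once
Reagents that add atoms: none
Why: Dehydrochlorination by the first equivalent of n-BuLi and chlorine–lithium exchange by the second (the classical dichlorovinyl ether route to ynol ethers) give the lithium acetylide, which methanol protonates at −78 °C before ring metalation can compete.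

Step 15
Reactants: 15 racemic 3,4-dimethoxy-2-(DEF-aryloxy)cyclobut-2-en-1-one; 25 AB ynol ether
Product: 30 2,3-dimethoxy-4-(DEF-aryloxy)-5-(AB-aryloxy)phenol, via vinylketene 26 (not isolated), via vinylcyclobutenone 27 (not isolated), via dienylketene 28 (not isolated), via cyclohexadienone 29 (not isolated)
Conditions: 25 (1.5 equiv), toluene (0.05 M), 80 °C then 110 °C, sealed tube, Ar
Reagents that add atoms: none
Why: Heat opens 15 by a conrotatory four-electron electrocyclic reaction, the 4-methoxy group turning outward, to vinylketene 26; ynol ether 25 adds across the ketene C=C in a [2+2] cycloaddition, its nucleophilic CH terminus bonding to the ketene carbonyl carbon (future C3) and its oxygen-bearing carbon (C1) to the aryloxy-bearing ketene carbon (C6), to give vinylcyclobutenone 27. A second four-electron opening, aryloxy outward and methoxyvinyl inward, gives the (Z)-dienylketene 28, and ring C closes by a thermal disrotatory six-electron electrocyclisation that forms C3–C4, after which cyclohexadienone 29 tautomerises to phenol 30. This is the Danheiser benzannulation of a cyclobutenone with an alkynyl ether, here applied to an aryloxyalkyne and a fully oxygenated cyclobutenone. No stereocentre is created and the racemic centre of 15 becomes the aromatic C4. The step needs regioselectivity in the [2+2] event, secured by the polarisation of the ynol ether that puts the lone C2–H between C1–O–ring B and the new C3–OH, and inward rotation of the vinyl group, secured by the outward preference of the oxygen donor on the same carbon. An aryl ethynyl ether has no hydrogen for retro-ene loss of ketene and so should tolerate the temperature.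

Step 16
Reactants: 30 2,3-dimethoxy-4-(DEF-aryloxy)-5-(AB-aryloxy)phenol
Product: 31 CNP0114537.0 (hexadecahydroxy hexamer, target)
Conditions: BBr3 (30 equiv), CH2Cl2, −78 °C → rt, Ar; then degassed H2O, 0 °C
Reagents that add atoms: none
Why: BBr3 cleaves aryl methyl ethers by Lewis acid complexation and bromide attack at methyl while diaryl ether bonds are inert, and exclusion of air protects the pyrogallol-type rings C, E and F of the product.

**Compound list**

1 | 5-bromo-1,2,3-trimethoxybenzene | COc1cc(Br)cc(OC)c1OC | starting material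
2 | 6-bromo-2,3,4-trimethoxybenzaldehyde | O=Cc1c(Br)cc(OC)c(OC)c1OC | intermediate
3 | 4-bromo-2,6-dimethoxyphenol | Oc1c(OC)cc(Br)cc1OC | starting material
4 | 6-(4-bromo-2,6-dimethoxyphenoxy)-2,3,4-trimethoxybenzaldehyde | O=Cc1c(Oc2c(OC)cc(Br)cc2OC)cc(OC)c(OC)c1OC | intermediate
5 | 6-(4-bromo-2,6-dimethoxyphenoxy)-2,3,4-trimethoxyphenyl formate (formed in the flask) | O=COc1c(Oc2c(OC)cc(Br)cc2OC)cc(OC)c(OC)c1OC | intermediate
6 | 6-(4-bromo-2,6-dimethoxyphenoxy)-2,3,4-trimethoxyphenol | Oc1c(Oc2c(OC)cc(Br)cc2OC)cc(OC)c(OC)c1OC | intermediate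
7 | (3,4,5-trimethoxyphenyl)boronic acid | COc1cc(B(O)O)cc(OC)c1OC | starting material
8 | 5-bromo-1,3-dimethoxy-2-[3,4,5-trimethoxy-2-(3,4,5-trimethoxyphenoxy)phenoxy]benzene (DEF bromide) | Brc1cc(OC)c(Oc2cc(OC)c(OC)c(OC)c2Oc2cc(OC)c(OC)c(OC)c2)c(OC)c1 | intermediate
9 | 3,5-dimethoxy-4-[3,4,5-trimethoxy-2-(3,4,5-trimethoxyphenoxy)phenoxy]phenol (DEF phenol) | Oc1cc(OC)c(Oc2cc(OC)c(OC)c(OC)c2Oc2cc(OC)c(OC)c(OC)c2)c(OC)c1 | intermediate
10 | squaric acid (3,4-dihydroxycyclobut-3-ene-1,2-dione) | OC1=C(O)C(=O)C1=O | starting material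
11 | squaric acid dichloride (3,4-dichlorocyclobut-3-ene-1,2-dione) | ClC1=C(Cl)C(=O)C1=O | intermediate
12 | 3-chloro-4-methoxycyclobut-3-ene-1,2-dione (formed in the flask) | COC1=C(Cl)C(=O)C1=O | intermediate
13 | 3-methoxy-4-(DEF-aryloxy)cyclobut-3-ene-1,2-dione | COC1=C(Oc2cc(OC)c(Oc3cc(OC)c(OC)c(OC)c3Oc3cc(OC)c(OC)c(OC)c3)c(OC)c2)C(=O)C1=O | intermediate
14 | racemic 4-hydroxy-3-methoxy-2-(DEF-aryloxy)cyclobut-2-en-1-one | O=C1C(Oc2cc(OC)c(Oc3cc(OC)c(OC)c(OC)c3Oc3cc(OC)c(OC)c(OC)c3)c(OC)c2)=C(OC)C1O | intermediate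
15 | racemic 3,4-dimethoxy-2-(DEF-aryloxy)cyclobut-2-en-1-one | O=C1C(Oc2cc(OC)c(Oc3cc(OC)c(OC)c(OC)c3Oc3cc(OC)c(OC)c(OC)c3)c(OC)c2)=C(OC)C1OC | intermediate
16 | 2-(benzyloxy)-5-bromo-1,3-dimethoxybenzene | COc1cc(Br)cc(OC)c1OCc1ccccc1 | intermediate
17 | 2,4,6-trimethoxyphenol | Oc1c(OC)cc(OC)cc1OC | starting material
18 | 2-(benzyloxy)-1,3-dimethoxy-5-(2,4,6-trimethoxyphenoxy)benzene | COc1cc(Oc2c(OC)cc(OC)cc2OC)cc(OC)c1OCc1ccccc1 | intermediate
19 | 2,6-dimethoxy-4-(2,4,6-trimethoxyphenoxy)phenol (AB phenol) | Oc1c(OC)cc(Oc2c(OC)cc(OC)cc2OC)cc1OC | intermediate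
20 | trichloroethylene | ClC=C(Cl)Cl | starting material
21 | dichloroacetylene (formed in the flask) | ClC#CCl | intermediate
22 | 2-{[(E)-1,2-dichloroethenyl]oxy}-1,3-dimethoxy-5-(2,4,6-trimethoxyphenoxy)benzene | Cl/C=C(/Cl)Oc1c(OC)cc(Oc2c(OC)cc(OC)cc2OC)cc1OC | intermediate
23 | 2-[(chloroethynyl)oxy]-1,3-dimethoxy-5-(2,4,6-trimethoxyphenoxy)benzene (formed in the flask) | ClC#COc1c(OC)cc(Oc2c(OC)cc(OC)cc2OC)cc1OC | intermediate
24 | lithium [2,6-dimethoxy-4-(2,4,6-trimethoxyphenoxy)phenoxy]acetylide (formed in the flask) | [Li]C#COc1c(OC)cc(Oc2c(OC)cc(OC)cc2OC)cc1OC | intermediate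
25 | 2-(ethynyloxy)-1,3-dimethoxy-5-(2,4,6-trimethoxyphenoxy)benzene (AB ynol ether) | C#COc1c(OC)cc(Oc2c(OC)cc(OC)cc2OC)cc1OC | intermediate
26 | (3Z)-2-(DEF-aryloxy)-3,4-dimethoxybuta-1,3-dien-1-one (vinylketene, transient) | O=C=C(Oc1cc(OC)c(Oc2cc(OC)c(OC)c(OC)c2Oc2cc(OC)c(OC)c(OC)c2)c(OC)c1)/C(OC)=C/OC | intermediate
27 | racemic 3-(AB-aryloxy)-4-(DEF-aryloxy)-4-[(Z)-1,2-dimethoxyethenyl]cyclobut-2-en-1-one (transient) | O=C1C=C(Oc2c(OC)cc(Oc3c(OC)cc(OC)cc3OC)cc2OC)C1(Oc2cc(OC)c(Oc3cc(OC)c(OC)c(OC)c3Oc3cc(OC)c(OC)c(OC)c3)c(OC)c2)/C(OC)=C/OC | intermediate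
28 | (3Z,5Z)-3-(AB-aryloxy)-4-(DEF-aryloxy)-5,6-dimethoxyhexa-1,3,5-trien-1-one (dienylketene, transient) | O=C=C/C(Oc1c(OC)cc(Oc2c(OC)cc(OC)cc2OC)cc1OC)=C(Oc1cc(OC)c(Oc2cc(OC)c(OC)c(OC)c2Oc2cc(OC)c(OC)c(OC)c2)c(OC)c1)\C(OC)=C\OC | intermediate
29 | racemic 3-(AB-aryloxy)-4-(DEF-aryloxy)-5,6-dimethoxycyclohexa-2,4-dien-1-one (transient) | O=C1C=C(Oc2c(OC)cc(Oc3c(OC)cc(OC)cc3OC)cc2OC)C(Oc2cc(OC)c(Oc3cc(OC)c(OC)c(OC)c3Oc3cc(OC)c(OC)c(OC)c3)c(OC)c2)=C(OC)C1OC | intermediate
30 | 2,3-dimethoxy-4-(DEF-aryloxy)-5-(AB-aryloxy)phenol (pentadecamethyl hexamer, free ring C hydroxyl at C3) | COc1cc(OC)c(Oc2cc(OC)c(Oc3cc(O)c(OC)c(OC)c3Oc3cc(OC)c(Oc4cc(OC)c(OC)c(OC)c4Oc4cc(OC)c(OC)c(OC)c4)c(OC)c3)c(OC)c2)c(OC)c1 | intermediate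
31 | CNP0114537.0 | Oc1cc(O)c(Oc2cc(O)c(Oc3cc(O)c(O)c(O)c3Oc3cc(O)c(Oc4cc(O)c(O)c(O)c4Oc4cc(O)c(O)c(O)c4)c(O)c3)c(O)c2)c(O)c1 | target

**Count and risks**

Total step count: 16. Longest linear sequence: 10 steps (1, 2, 3, 4, 5, 7, 8, 9, 15, 16).

Steps most likely to fail:

Step 15. The electron-rich vinylketene may dimerise or acylate the product phenol faster than the weakly nucleophilic aryloxyalkyne captures it, and the alkyne may oligomerise at 110 °C. The fallback takes ring C from arene 2 instead of building it. It sets out from 19 (with 2 and 8) and comes back to the route at 31. Phenol 19 and bromoaldehyde 2 are coupled (CuI, picolinic acid, K3PO4, DMSO, 90 °C) to 6-(AB-aryloxy)-2,3,4-trimethoxybenzaldehyde F1. mCPBA then gives 6-(AB-aryloxy)-2,3,4-trimethoxyphenyl formate F2, and K2CO3/MeOH gives 6-(AB-aryloxy)-2,3,4-trimethoxyphenol F3. A second Ullmann coupling of this hindered phenol with the unhindered bromide 8 under the same copper conditions gives the hexadecamethyl ether of the target F4. BBr3 as in step 16 then gives 31.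

Step 8. Hydride may add to the other carbonyl with poor regioselection, or add at the aryloxy-bearing ring carbon and expel the aryloxide. The fallback removes the choice between two different carbonyls. It sets out from 9 and 11 and comes back at 15. Two equivalents of 9 with 11 and iPr2NEt give the symmetrical 3,4-bis(DEF-aryloxy)cyclobut-3-ene-1,2-dione F5. LiAlH(OtBu)3 reduces either carbonyl to the same racemic 4-hydroxy-2,3-bis(DEF-aryloxy)cyclobut-2-en-1-one F6, and Ag2O/MeI gives racemic 4-methoxy-2,3-bis(DEF-aryloxy)cyclobut-2-en-1-one F7. MeOH with Et3N at 0 °C then exchanges only the aryloxy group on the β-carbon, the sole position open to addition–elimination, giving 15 and returning one equivalent of 9.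

Step 14. The terminal aryloxyacetylene may oligomerise or hydrate during concentration and purification, and part of the n-BuLi may metalate a ring position flanked by two oxygens. The fallback isolates a capped surrogate. It sets out from 22 and comes back at 25. Acetylide 24 is generated as before but quenched with Me3SiCl to give 2-{[(trimethylsilyl)ethynyl]oxy}-1,3-dimethoxy-5-(2,4,6-trimethoxyphenoxy)benzene F8, which can be chromatographed and stored. K2CO3 (cat.) in MeOH/THF at 0 °C releases 25 immediately before step 15.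

**Further compounds**

F1 | step 15 | 6-(AB-aryloxy)-2,3,4-trimethoxybenzaldehyde | O=Cc1c(Oc2c(OC)cc(Oc3c(OC)cc(OC)cc3OC)cc2OC)cc(OC)c(OC)c1OC
F2 | step 15 | 6-(AB-aryloxy)-2,3,4-trimethoxyphenyl formate | O=COc1c(Oc2c(OC)cc(Oc3c(OC)cc(OC)cc3OC)cc2OC)cc(OC)c(OC)c1OC
F3 | step 15 | 6-(AB-aryloxy)-2,3,4-trimethoxyphenol | Oc1c(Oc2c(OC)cc(Oc3c(OC)cc(OC)cc3OC)cc2OC)cc(OC)c(OC)c1OC
F4 | step 15 | hexadecamethyl ether of the target | COc1cc(OC)c(Oc2cc(OC)c(Oc3cc(OC)c(OC)c(OC)c3Oc3cc(OC)c(Oc4cc(OC)c(OC)c(OC)c4Oc4cc(OC)c(OC)c(OC)c4)c(OC)c3)c(OC)c2)c(OC)c1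
F5 | step 8 | 3,4-bis(DEF-aryloxy)cyclobut-3-ene-1,2-dione | O=C1C(=O)C(Oc2cc(OC)c(Oc3cc(OC)c(OC)c(OC)c3Oc3cc(OC)c(OC)c(OC)c3)c(OC)c2)=C1Oc1cc(OC)c(Oc2cc(OC)c(OC)c(OC)c2Oc2cc(OC)c(OC)c(OC)c2)c(OC)c1
F6 | step 8 | racemic 4-hydroxy-2,3-bis(DEF-aryloxy)cyclobut-2-en-1-one | O=C1C(Oc2cc(OC)c(Oc3cc(OC)c(OC)c(OC)c3Oc3cc(OC)c(OC)c(OC)c3)c(OC)c2)=C(Oc2cc(OC)c(Oc3cc(OC)c(OC)c(OC)c3Oc3cc(OC)c(OC)c(OC)c3)c(OC)c2)C1O
F7 | step 8 | racemic 4-methoxy-2,3-bis(DEF-aryloxy)cyclobut-2-en-1-one | O=C1C(Oc2cc(OC)c(Oc3cc(OC)c(OC)c(OC)c3Oc3cc(OC)c(OC)c(OC)c3)c(OC)c2)=C(Oc2cc(OC)c(Oc3cc(OC)c(OC)c(OC)c3Oc3cc(OC)c(OC)c(OC)c3)c(OC)c2)C1OC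
F8 | step 14 | 2-{[(trimethylsilyl)ethynyl]oxy}-1,3-dimethoxy-5-(2,4,6-trimethoxyphenoxy)benzene | C[Si](C)(C)C#COc1c(OC)cc(Oc2c(OC)cc(OC)cc2OC)cc1OC
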